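Follow y, the fraction of the starting material charged that is not yet product, whether free or held in idle adduct.

| setting | zeta | gamma | theta |
|---|---|---|---|
| starting material | 0.050 M (fed, over 4.0 s) | 0.050 M (fed, over 4.0 s) | 0.050 M (fed, over 4.0 s) |
| coupling partner | 1.10 equiv | 1.70 equiv | 2.50 equiv |
| free catalyst | 2.5 mol% | 2.5 mol% | 2.5 mol% |
| time | 50 s | 50 s | 50 s |

    coupling partner + free catalyst → catalyst intermediate A (k1 = 580 M⁻¹ s⁻¹)
    catalyst intermediate A → released group + catalyst intermediate B (k2 = 4.4 s⁻¹)
    starting material + catalyst intermediate B ⇌ catalyst intermediate C (K3 = 6.6 M⁻¹, k3 = 82 M⁻¹ s⁻¹)
    catalyst intermediate C → free catalyst + product (k4 = 42 s⁻¹)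
    starting material + released group ⇌ idle adduct, settled at all times (K5 = 11 M⁻¹)

- amounts and yields of released group count idle adduct too
- what has gone from starting material into another species counts as reacted, even if it can come back
- run time (zeta): 50 s

- part of the starting material that has reacted at the end, zeta
- part of the starting material that has reacted at the end, gamma
- part of the starting material that has reacted at the end, theta
- what raising the equivalents of coupling partner from its lowest to its highest value here does to the part of the starting material that has reacted (changes below 5 percentage points count as none) (it falls / it rises / no change)

My own reckoning: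

1. Take y = 0.100 and compare rates there. Catalyst intermediate B captures starting material at about 0.410 s⁻¹, slower than catalyst intermediate A releases at 4.4 s⁻¹. So at this y, catalyst intermediate B is the resting state and capture the rate-limiting step.

2. Check the coupling partner. In zeta the surplus, what remains once the starting material and the catalyst have each taken their share, by itself rebinds free catalyst at 2.18 s⁻¹, faster than that capture, so leave the equivalents out of the reckoning.

3. Correct capture for return. Catalyst intermediate C goes on at 42 s⁻¹ and back at 12.4 s⁻¹, so 77.2% of captures count.

4. Define the clearing time, the time in which free starting material falls by a factor e with all catalyst waiting as catalyst intermediate B: τ = 12.6 s.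

5. Correct for the idle adduct. Taking released group equal to product, free starting material is y/(1 + a(1 − y)), with a = 0.550.

6. Add the release wait, since at the full charge capture, 4.10 s⁻¹, is close to release. Release costs R(1 − y), with R = 9.09 s. Half the feed, 2.00 s, is lost as well.

7. Integrate the waits into the clock: t(y) = half the feed + R(1 − y) + τ[(1 + a) ln(1/y) − a(1 − y)].

8. Read it. At y = 0.100 the clock shows 49.0 s, close to the run time of 50 s. Free starting material is then a fraction 0.0669, so I commit to 93.3% reacted in zeta, gamma and theta, and to no change.

The forecast gives 92%, 93% and 93.5% for zeta, gamma and theta, and no change, holding that “extra partner barely matters”. It lets the three rise slightly, where my clock gives one number.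

The simulation gives 92.8%, 93.3% and 93.5%, a change of 0.65 percentage points, so no change. In zeta, 16.6% of the coupling partner is still free at the end. Now lower the loading: in a flask like theta with 0.62 mol% of free catalyst, τ stretches to 51.0 s. Set to that flask's simulated product of 41.9%, so y = 58.1% of the charge, the clock reads 48.6 s, and that flask holds 49.0% starting material at 50.0 s.

The constants belong to no real substance; what happens was integrated by code.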